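**Retrosynthetic overview**
- The target is the seco-acid of a depsidone: the last disconnection is the lactone C(=O)–O bond (hydrolysis), preceded by O-debenzylation.
- Key disconnection: the diaryl ether C–O bond of the depsidone is made from a depside (aryl salicylate) by an intramolecular dehydrogenative C–H/O–H coupling (the new step).
- The depside comes from mono-benzylated olivetol and a 5-substituted benzodioxinone (transacylation); the pentanoyl ketone is carried as a 1,1-disubstituted alkene and released by ozonolysis.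
- The benzodioxinone comes from the commercial 5,7-dihydroxy acetonide by O-methylation, triflation and Suzuki coupling.
- Ring order: both benzene rings are bought; the only ring formed is the central 1,4-dioxepinone (step 7), and it is opened again in step 9.

Assumption: the target SMILES has no stereocentre or stereo double bond and the diaryl ether axis is not configurationally stable, so there is no enantiomer to control; the keto acid is drawn open although it equilibrates with its lactol (3-butyl-3-hydroxyphthalide) tautomer; boronate 4 is taken as purchasable.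

**Step 1**
Reactants: 1 5,7-dihydroxy-2,2-dimethyl-4H-1,3-benzodioxin-4-one
Product: 2 5-hydroxy-7-methoxy-2,2-dimethyl-4H-1,3-benzodioxin-4-one
Conditions: MeI (1.05 equiv), K2CO3 (1.1 equiv), acetone, rt
Reagents that add atoms: iodomethane, CI
Why: Williamson etherification; the 5-OH is hydrogen-bonded to the C4 carbonyl and stays untouched, so only the 7-OH is methylated.

**Step 2**
Reactants: 2 5-hydroxy-7-methoxy-2,2-dimethyl-4H-1,3-benzodioxin-4-one
Product: 3 7-methoxy-2,2-dimethyl-4-oxo-4H-1,3-benzodioxin-5-yl trifluoromethanesulfonate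
Conditions: Tf2O (1.2 equiv), pyridine, CH2Cl2, 0 °C
Reagents that add atoms: trifluoromethanesulfonic anhydride, O=S(=O)(OS(=O)(=O)C(F)(F)F)C(F)(F)F
Why: O-sulfonylation of the chelated phenol turns it into a cross-coupling handle (aryl triflate formation).

**Step 3**
Reactants: 3 7-methoxy-2,2-dimethyl-4-oxo-4H-1,3-benzodioxin-5-yl trifluoromethanesulfonate; 4 2-(hex-1-en-2-yl)-4,4,5,5-tetramethyl-1,3,2-dioxaborolane
Product: 5 5-(hex-1-en-2-yl)-7-methoxy-2,2-dimethyl-4H-1,3-benzodioxin-4-one
Conditions: Pd(dppf)Cl2 (5 mol%), K3PO4 (3 equiv), THF/H2O 10:1, 65 °C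
Reagents that add atoms: none
Why: Suzuki–Miyaura coupling of an electron-poor aryl triflate with an alkenyl boronate; the alkene is the masked pentanoyl group, which avoids the pseudo-acid chemistry of a free 2-acylbenzoate.

**Step 4**
Reactants: 6 olivetol (5-pentylbenzene-1,3-diol)
Product: 7 3-(benzyloxy)-5-pentylphenol
Conditions: BnBr (1.0 equiv), K2CO3 (1.0 equiv), acetone, reflux; recover and recycle olivetol
Reagents that add atoms: benzyl bromide, BrCc1ccccc1
Why: Williamson mono-etherification of a symmetric diol; it is statistical but the mono-ether separates easily from diol and bis-ether.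

**Step 5**
Reactants: 5 5-(hex-1-en-2-yl)-7-methoxy-2,2-dimethyl-4H-1,3-benzodioxin-4-one; 7 3-(benzyloxy)-5-pentylphenol (1.3 equiv)
Product: 8 3-(benzyloxy)-5-pentylphenyl 2-(hex-1-en-2-yl)-6-hydroxy-4-methoxybenzoate
Conditions: Cs2CO3 (1.2 equiv), DMF, 60 °C
Reagents that add atoms: none
Why: Anionic transacylation (addition–elimination) of the benzodioxinone by the phenoxide of 7, driven by irreversible loss of acetone; it forms the depside and frees the salicylate OH needed in step 7.

**Step 6**
Reactants: 8 3-(benzyloxy)-5-pentylphenyl 2-(hex-1-en-2-yl)-6-hydroxy-4-methoxybenzoate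
Product: 10 3-(benzyloxy)-5-pentylphenyl 2-hydroxy-4-methoxy-6-pentanoylbenzoate, via secondary ozonide 9 (not isolated)
Conditions: O3, CH2Cl2, −78 °C (Sudan III end point); then PPh3 (1.2 equiv), −78 °C to rt
Reagents that add atoms: ozone, [O-][O+]=O
Why: Criegee ozonolysis; the 1,1-disubstituted styrene reacts far faster than the aryl ethers at −78 °C, and reductive work-up gives the aryl butyl ketone.

**Step 7**
Reactants: 10 3-(benzyloxy)-5-pentylphenyl 2-hydroxy-4-methoxy-6-pentanoylbenzoate
Product: 11 8-(benzyloxy)-3-methoxy-1-pentanoyl-6-pentyl-11H-dibenzo[b,e][1,4]dioxepin-11-one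
Conditions: 3,6-di-tert-butyl-9-mesityl-10-phenylacridinium BF4 (5 mol%), Co(dmgH)2(py)Cl (8 mol%), DCE/HFIP 10:1, 0.01 M, 455 nm LEDs, Ar, 25 °C
Reagents that add atoms: none
Why: Proposed new method: acceptorless photocatalytic intramolecular dehydrogenative C–H aryloxylation — the excited acridinium (about +2.0 V) oxidises the benzyloxy-bearing ring of 10 (the more electron-rich arene, since the salicylate ring carries two carbonyl groups) to its radical cation, whose charge lies para and ortho to OBn; the tethered salicylate OH reaches only the two carbons ortho to the ester oxygen and should add at the one para to OBn (the ipso ester carbon is meta to OBn and unactivated, and C–C coupling through this tether is geometrically impossible); proton loss gives a cyclohexadienyl radical that the cobaloxime cycle aromatises with release of H2 while returning the acridine radical to the acridinium; with no terminal oxidant and no free phenol on the product ring, the more electron-rich depsidone 11 can only form a radical cation that decays by back electron transfer, which addresses the over-oxidation that limits classical phenol-oxidation routes from depsides to depsidones; closest known reaction types are acridinium-photocatalysed site-selective arene C–H amination (including hydrogen-evolving variants with cobaloximes), photoinduced-electron-transfer cyclisation of arene radical cations onto tethered OH or CO2H groups, and photocatalytic dehydrogenative lactonisation of biaryl-2-carboxylic acids, none of which has been shown with a phenol O-nucleophile to form a diaryl ether or a seven-membered depsidone ring.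

**Step 8**
Reactants: 11 8-(benzyloxy)-3-methoxy-1-pentanoyl-6-pentyl-11H-dibenzo[b,e][1,4]dioxepin-11-one
Product: 12 8-hydroxy-3-methoxy-1-pentanoyl-6-pentyl-11H-dibenzo[b,e][1,4]dioxepin-11-one
Conditions: H2 (1 atm), 10% Pd/C, EtOAc, rt; stop after 1 equiv H2
Reagents that add atoms: none
Why: Catalytic hydrogenolysis of the benzyl aryl ether; the hindered aryl ketone and the lactone reduce more slowly in neutral EtOAc.

**Step 9**
Reactants: 12 8-hydroxy-3-methoxy-1-pentanoyl-6-pentyl-11H-dibenzo[b,e][1,4]dioxepin-11-one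
Product: 13 2-(2,4-dihydroxy-6-pentylphenoxy)-4-methoxy-6-pentanoylbenzoic acid
Conditions: LiOH·H2O (4 equiv), degassed THF/H2O 3:1, Ar, 0 °C to rt; then cold 1 M HCl to pH 3, 0 °C
Reagents that add atoms: lithium hydroxide, [Li+].[OH-]
Why: Saponification of the strained aryl ester of the depsidone, assisted by the neighbouring ketone; cold, mild acidification gives the keto acid without dehydration to the butylidenephthalide, and no stereocentre is formed.

**Compound list**
1 | 5,7-dihydroxy-2,2-dimethyl-4H-1,3-benzodioxin-4-one | CC1(C)OC(=O)c2c(O)cc(O)cc2O1 | starting material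
2 | 5-hydroxy-7-methoxy-2,2-dimethyl-4H-1,3-benzodioxin-4-one | CC1(C)OC(=O)c2c(O)cc(OC)cc2O1 | intermediate
3 | 7-methoxy-2,2-dimethyl-4-oxo-4H-1,3-benzodioxin-5-yl trifluoromethanesulfonate | CC1(C)OC(=O)c2c(OS(=O)(=O)C(F)(F)F)cc(OC)cc2O1 | intermediate
4 | 2-(hex-1-en-2-yl)-4,4,5,5-tetramethyl-1,3,2-dioxaborolane | C=C(CCCC)B1OC(C)(C)C(C)(C)O1 | starting material
5 | 5-(hex-1-en-2-yl)-7-methoxy-2,2-dimethyl-4H-1,3-benzodioxin-4-one | C=C(CCCC)c1cc(OC)cc2OC(C)(C)OC(=O)c12 | intermediate
6 | olivetol (5-pentylbenzene-1,3-diol) | CCCCCc1cc(O)cc(O)c1 | starting material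
7 | 3-(benzyloxy)-5-pentylphenol | CCCCCc1cc(O)cc(OCc2ccccc2)c1 | intermediate
8 | 3-(benzyloxy)-5-pentylphenyl 2-(hex-1-en-2-yl)-6-hydroxy-4-methoxybenzoate | CCCCCc1cc(OCc2ccccc2)cc(OC(=O)c2c(O)cc(OC)cc2C(=C)CCCC)c1 | intermediate
9 | 3-(benzyloxy)-5-pentylphenyl 2-(3-butyl-1,2,4-trioxolan-3-yl)-6-hydroxy-4-methoxybenzoate (secondary ozonide) | CCCCCc1cc(OCc2ccccc2)cc(OC(=O)c2c(O)cc(OC)cc2C3(CCCC)OCOO3)c1 | intermediate
10 | 3-(benzyloxy)-5-pentylphenyl 2-hydroxy-4-methoxy-6-pentanoylbenzoate | CCCCCc1cc(OCc2ccccc2)cc(OC(=O)c2c(O)cc(OC)cc2C(=O)CCCC)c1 | intermediate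
11 | 8-(benzyloxy)-3-methoxy-1-pentanoyl-6-pentyl-11H-dibenzo[b,e][1,4]dioxepin-11-one | CCCCCc1cc(OCc2ccccc2)cc2OC(=O)c3c(C(=O)CCCC)cc(OC)cc3Oc12 | intermediate
12 | 8-hydroxy-3-methoxy-1-pentanoyl-6-pentyl-11H-dibenzo[b,e][1,4]dioxepin-11-one | CCCCCc1cc(O)cc2OC(=O)c3c(C(=O)CCCC)cc(OC)cc3Oc12 | intermediate
13 | 2-(2,4-dihydroxy-6-pentylphenoxy)-4-methoxy-6-pentanoylbenzoic acid | CCCCCc1cc(O)cc(O)c1Oc1cc(OC)cc(C(=O)CCCC)c1C(=O)O | target

**Step count and risk**
Total steps: 9. Longest linear sequence: 8 steps (steps 1, 2, 3, 5, 6, 7, 8, 9 from compound 1); step 4 is a one-step side branch.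

The three steps most likely to fail:

1. Step 7 (the proposed new reaction). Likely failure modes are quenching of the photocatalyst by the salicylate phenol, attack ortho instead of para to OBn, and benzylic oxidation. The fallback is a convergent route by known chemistry that sets out from olivetol 6 and dioxinone 5 and comes back at target 13. Olivetol 6 is bis-benzylated (BnBr, K2CO3, DMF) to 1,3-bis(benzyloxy)-5-pentylbenzene F1, which NBS in MeCN brominates para to one benzyloxy group to give 1-bromo-2,4-bis(benzyloxy)-6-pentylbenzene F2; palladium-catalysed hydroxylation (Pd2(dba)3, tBuXPhos, KOH, dioxane/H2O, 100 °C) gives 2,4-bis(benzyloxy)-6-pentylphenol F3. In parallel, dioxinone 5 is opened with sodium benzyloxide (BnOH, NaH, THF) to benzyl 2-(hex-1-en-2-yl)-6-hydroxy-4-methoxybenzoate F4, which Tf2O/pyridine converts into benzyl 2-(hex-1-en-2-yl)-4-methoxy-6-(trifluoromethylsulfonyloxy)benzoate F5. Palladium-catalysed diaryl ether coupling of F5 with F3 (Pd2(dba)3, tBuXPhos, K3PO4, toluene, 100 °C) gives benzyl 2-[2,4-bis(benzyloxy)-6-pentylphenoxy]-6-(hex-1-en-2-yl)-4-methoxybenzoate F6. Ozonolysis (O3, CH2Cl2, −78 °C) passes through benzyl 2-[2,4-bis(benzyloxy)-6-pentylphenoxy]-6-(3-butyl-1,2,4-trioxolan-3-yl)-4-methoxybenzoate F7, and PPh3 work-up gives benzyl 2-[2,4-bis(benzyloxy)-6-pentylphenoxy]-4-methoxy-6-pentanoylbenzoate F8. Hydrogenolysis of all three benzyl groups (H2, Pd/C, EtOAc) then gives 13.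

2. Step 5 (addition of a phenoxide to a carbonyl flanked by two ortho substituents). The fallback sets out from 5 and 7 and comes back at 8. Instead of anionic addition–elimination, 5 is irradiated at 300 nm in CH2Cl2 at rt in the presence of 7; photochemical loss of acetone gives the neutral, unhindered o-quinoketene 5-(hex-1-en-2-yl)-3-methoxy-6-(oxomethylidene)cyclohexa-2,4-dien-1-one F9, which is trapped by phenol 7 at the ketene carbon to give 8 directly.

3. Step 8 (possible over-reduction of the aryl ketone during hydrogenolysis). The fallback sets out from 11 and comes back at 12. It replaces reductive cleavage by non-reductive Lewis-acid dealkylation: BCl3 with pentamethylbenzene as benzyl-cation scavenger, CH2Cl2, −78 °C. The methyl ether is para to the lactone carbonyl and not chelated, so it survives, and no new compound is made on the way.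

**Further compounds**
F1 | step 7 | 1,3-bis(benzyloxy)-5-pentylbenzene | CCCCCc1cc(OCc2ccccc2)cc(OCc2ccccc2)c1
F2 | step 7 | 1-bromo-2,4-bis(benzyloxy)-6-pentylbenzene | CCCCCc1cc(OCc2ccccc2)cc(OCc2ccccc2)c1Br
F3 | step 7 | 2,4-bis(benzyloxy)-6-pentylphenol | CCCCCc1cc(OCc2ccccc2)cc(OCc2ccccc2)c1O
F4 | step 7 | benzyl 2-(hex-1-en-2-yl)-6-hydroxy-4-methoxybenzoate | C=C(CCCC)c1cc(OC)cc(O)c1C(=O)OCc1ccccc1
F5 | step 7 | benzyl 2-(hex-1-en-2-yl)-4-methoxy-6-(trifluoromethylsulfonyloxy)benzoate | C=C(CCCC)c1cc(OC)cc(OS(=O)(=O)C(F)(F)F)c1C(=O)OCc1ccccc1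
F6 | step 7 | benzyl 2-[2,4-bis(benzyloxy)-6-pentylphenoxy]-6-(hex-1-en-2-yl)-4-methoxybenzoate | CCCCCc1cc(OCc2ccccc2)cc(OCc2ccccc2)c1Oc1cc(OC)cc(C(=C)CCCC)c1C(=O)OCc1ccccc1
F7 | step 7 | benzyl 2-[2,4-bis(benzyloxy)-6-pentylphenoxy]-6-(3-butyl-1,2,4-trioxolan-3-yl)-4-methoxybenzoate | CCCCCc1cc(OCc2ccccc2)cc(OCc2ccccc2)c1Oc1cc(OC)cc(C3(CCCC)OCOO3)c1C(=O)OCc1ccccc1
F8 | step 7 | benzyl 2-[2,4-bis(benzyloxy)-6-pentylphenoxy]-4-methoxy-6-pentanoylbenzoate | CCCCCc1cc(OCc2ccccc2)cc(OCc2ccccc2)c1Oc1cc(OC)cc(C(=O)CCCC)c1C(=O)OCc1ccccc1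
F9 | step 5 | 5-(hex-1-en-2-yl)-3-methoxy-6-(oxomethylidene)cyclohexa-2,4-dien-1-one | O=C=C1C(=O)C=C(OC)C=C1C(=C)CCCC
F0 | step 8 | none | none
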